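**Retrosynthetic overview**
- The target is a meso 1,4-diketone. Its C4 carbonyl and the benzylic CH2 carried by C2 are 1,4-related, so they are read as the C=O and the O-bearing C5 of a γ-aryl-γ-butyrolactone. Target C3 and C2 are then lactone C3 and C4, and the meso pair corresponds to the 3,4-trans lactone.
- Endgame: target 20 ⇐ hydrogenolysis of six benzyl ethers and the benzylic C–OH of 19 ⇐ dithiane hydrolysis of 18 ⇐ opening of lactone 13 by an aryllithium (second aroyl group).
- Key disconnection: 13 ⇐ butenolide 6 + lithiated aryl dithiane 11 (masked C1 aroyl anion, forms C1–C2) + benzylic bromide 10 (forms C3–CH2), in one flask.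
- Building blocks: 6 from 4-(benzyloxy)benzaldehyde and ethyl propiolate; dithiane 9 from 2,4-dihydroxybenzaldehyde; aryl bromide 15 from 4-bromoresorcinol.
- Rings: the butenolide (step 2) is the only carbocyclic/heterocyclic ring built in the skeleton and is opened again in step 7; the dithiane ring (step 4) is a temporary mask removed in step 8.

Key step: step 5

Assumption: the target descriptors correspond to the meso (2R,3S) form, which is achiral, so racemic intermediates suffice and only relative configuration is controlled; γ-hydroxy ketones 18 and 19 are written open-chain although they may rest partly as cyclic hemiketals, which react alike in the following steps.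

**Step 1**
Reactants: 1 4-(benzyloxy)benzaldehyde; 2 ethyl propiolate
Product: 4 ethyl 4-[4-(benzyloxy)phenyl]-4-hydroxybut-2-ynoate (racemic), via lithium ethyl propiolate 3 (not isolated)
Conditions: n-BuLi, THF, −78 °C; then 1, −78 °C; AcOH quench at −78 °C
Reagents that add atoms: none
Why: Acetylide 1,2-addition to a non-enolisable aldehyde, with the cold acidic quench preventing retro-addition; the carbinol centre forms racemic, which is enough because this carbon ends as a CH2 group.

**Step 2**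
Reactants: 4 ethyl 4-[4-(benzyloxy)phenyl]-4-hydroxybut-2-ynoate
Product: 6 5-[4-(benzyloxy)phenyl]furan-2(5H)-one (racemic), via ethyl (Z)-4-[4-(benzyloxy)phenyl]-4-hydroxybut-2-enoate 5 (not isolated)
Conditions: H2 (1 atm), Lindlar catalyst, quinoline, EtOAc, rt; then PPTS (cat.), toluene, 40 °C
Reagents that add atoms: none
Why: Lindlar cis-semihydrogenation gives the Z-enoate, whose hydroxyl and ester are held cis so that acid-catalysed lactonisation closes the butenolide; the poisoned catalyst should leave the benzyl ether and the benzylic C–O bond intact.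

**Step 3**
Reactants: 7 2,4-dihydroxybenzaldehyde
Product: 8 2,4-bis(benzyloxy)benzaldehyde
Conditions: BnBr, K2CO3, DMF, 60 °C
Reagents that add atoms: benzyl bromide, BrCc1ccccc1
Why: Williamson ether synthesis; warm DMF with excess carbonate should also alkylate the hydrogen-bonded 2-hydroxyl.

**Step 4**
Reactants: 8 2,4-bis(benzyloxy)benzaldehyde
Product: 9 2-[2,4-bis(benzyloxy)phenyl]-1,3-dithiane
Conditions: HS(CH2)3SH, BF3·OEt2 (cat.), CH2Cl2, 0 °C to rt
Reagents that add atoms: propane-1,3-dithiol, SCCCS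
Why: Lewis-acid-catalysed dithioacetalisation of an aromatic aldehyde; catalytic BF3 at 0 °C is too mild to cleave the aryl benzyl ethers.

**Step 5**
Reactants: 9 2-[2,4-bis(benzyloxy)phenyl]-1,3-dithiane; 6 5-[4-(benzyloxy)phenyl]furan-2(5H)-one; 10 4-(benzyloxy)benzyl bromide
Product: 13 rac-(3S,4S,5S)-3-[4-(benzyloxy)benzyl]-4-{2-[2,4-bis(benzyloxy)phenyl]-1,3-dithian-2-yl}-5-[4-(benzyloxy)phenyl]dihydrofuran-2(3H)-one (3,4-trans-4,5-trans), via 2-lithio-1,3-dithiane 11 (not isolated), via lithium lactone enolate 12 (not isolated)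
Conditions: 9, n-BuLi, THF, −78 to −30 °C; then 6 added slowly, −78 °C; then 10, DMPU, −78 to −20 °C; aq NH4Cl
Reagents that add atoms: none
Why: Carbanion 11, stabilised by both sulfur atoms and the aryl group, adds in Michael fashion to C4 of butenolide 6 to give lactone enolate 12, which is C-alkylated (SN2) by bromide 10 once DMPU is added; the C1–C2 and C3–CH2 bonds of the target form in one flask and no ring is closed. The closest known reaction type is the tandem conjugate addition–enolate alkylation of 2-aryl-2-lithio-1,3-dithianes with butenolides used for trans-dibenzylbutyrolactone lignans. Lactone C4 is set by approach of the bulky nucleophile to the ring face opposite the C5 aryl group (4,5-trans), and C3 by alkylation of the planar five-ring enolate on the face opposite the new dithianyl substituent (3,4-trans). The step needs 1,4- over 1,2-addition, which the soft delocalised dithianyl anion in THF at −78 °C should secure, and addition faster than removal of the acidic C5–H, which low temperature and a low standing concentration of 6 should favour. Only the 3,4-trans relation has to be clean, because C5 later becomes CH2 and both C5 epimers would converge on the meso diketone.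

**Step 6**
Reactants: 14 4-bromoresorcinol (4-bromobenzene-1,3-diol)
Product: 15 2,4-bis(benzyloxy)-1-bromobenzene
Conditions: BnBr, K2CO3, acetone, reflux
Reagents that add atoms: benzyl bromide, BrCc1ccccc1
Why: Williamson ether synthesis of both phenols; the aryl bromide is inert under these conditions.

**Step 7**
Reactants: 13 the 3,4-trans-4,5-trans lactone; 15 2,4-bis(benzyloxy)-1-bromobenzene
Product: 18 1-[2,4-bis(benzyloxy)phenyl]-2-[4-(benzyloxy)benzyl]-3-{2-[2,4-bis(benzyloxy)phenyl]-1,3-dithian-2-yl}-4-[4-(benzyloxy)phenyl]-4-hydroxybutan-1-one (racemic; stereocentres as in 13), via 2,4-bis(benzyloxy)phenyllithium 16 (not isolated), via lithium hemiketal alkoxide 17 (not isolated)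
Conditions: 15, n-BuLi, THF, −78 °C; then 13, THF, −78 °C; AcOH quench at −78 °C
Reagents that add atoms: none
Why: Bromine–lithium exchange followed by nucleophilic acyl addition of the aryllithium to the lactone; at −78 °C the cyclic lithium hemiketal alkoxide 17 should persist and is protonated cold, so only one aryl group is introduced and no stereocentre is touched.

**Step 8**
Reactants: 18 the γ-hydroxy ketone dithiane
Product: 19 1,4-bis[2,4-bis(benzyloxy)phenyl]-2-[4-(benzyloxy)benzyl]-3-{[4-(benzyloxy)phenyl](hydroxy)methyl}butane-1,4-dione (racemic; stereocentres as in 18)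
Conditions: MeI (excess), CaCO3, MeCN–THF–H2O, 40 °C, dark
Reagents that add atoms: water, O
Why: S-alkylative hydrolysis of a 1,3-dithiane, in which methylation turns sulfur into a leaving group, the donor-substituted aryl stabilises the thionium ion and water delivers the ketone; the carbonate-buffered medium is chosen so that the new β-hydroxy ketone neither dehydrates nor epimerises at the two α-carbons.

**Step 9**
Reactants: 19 the hexabenzyl hydroxy diketone
Product: 20 meso-(2R,3S)-1,4-bis(2,4-dihydroxyphenyl)-2,3-bis(4-hydroxybenzyl)butane-1,4-dione (CNP0406969.1)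
Conditions: H2 (1 atm), Pd(OH)2/C, THF–MeOH, rt
Reagents that add atoms: none
Why: Catalytic hydrogenolysis should cleave the six aryl benzyl ethers and reduce the benzylic C–O bond of the (4-hydroxyphenyl)carbinol (free or as its hemiketal) to CH2, while the hydrogen-bonded 2-hydroxyaryl ketones resist reduction; neutral conditions should leave both α-stereocentres, and hence the meso configuration, unchanged.

**Compound list**
1 | 4-(benzyloxy)benzaldehyde | O=Cc1ccc(OCc2ccccc2)cc1 | starting material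
2 | ethyl propiolate | C#CC(=O)OCC | starting material
3 | lithium ethyl propiolate (not isolated) | [Li]C#CC(=O)OCC | intermediate
4 | ethyl 4-[4-(benzyloxy)phenyl]-4-hydroxybut-2-ynoate (racemic, one enantiomer drawn) | CCOC(=O)C#C[C@H](O)c1ccc(OCc2ccccc2)cc1 | intermediate
5 | ethyl (Z)-4-[4-(benzyloxy)phenyl]-4-hydroxybut-2-enoate (racemic, one enantiomer drawn; not isolated) | CCOC(=O)/C=C\[C@H](O)c1ccc(OCc2ccccc2)cc1 | intermediate
6 | 5-[4-(benzyloxy)phenyl]furan-2(5H)-one (racemic, one enantiomer drawn) | O=C1C=C[C@@H](c2ccc(OCc3ccccc3)cc2)O1 | intermediate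
7 | 2,4-dihydroxybenzaldehyde | O=Cc1ccc(O)cc1O | starting material
8 | 2,4-bis(benzyloxy)benzaldehyde | O=Cc1ccc(OCc2ccccc2)cc1OCc1ccccc1 | intermediate
9 | 2-[2,4-bis(benzyloxy)phenyl]-1,3-dithiane | C1CSC(SC1)c1ccc(OCc2ccccc2)cc1OCc1ccccc1 | intermediate
10 | 4-(benzyloxy)benzyl bromide | BrCc1ccc(OCc2ccccc2)cc1 | starting material
11 | 2-[2,4-bis(benzyloxy)phenyl]-2-lithio-1,3-dithiane (not isolated) | [Li]C1(SCCCS1)c1ccc(OCc2ccccc2)cc1OCc1ccccc1 | intermediate
12 | lithium 4,5-trans-4-{2-[2,4-bis(benzyloxy)phenyl]-1,3-dithian-2-yl}-5-[4-(benzyloxy)phenyl]-4,5-dihydrofuran-2-olate (racemic, one enantiomer drawn; not isolated) | C1=C(O[Li])O[C@H](c2ccc(OCc3ccccc3)cc2)[C@H]1C1(c2ccc(OCc3ccccc3)cc2OCc2ccccc2)SCCCS1 | intermediate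
13 | rac-(3S,4S,5S)-3-[4-(benzyloxy)benzyl]-4-{2-[2,4-bis(benzyloxy)phenyl]-1,3-dithian-2-yl}-5-[4-(benzyloxy)phenyl]dihydrofuran-2(3H)-one (3,4-trans-4,5-trans; one enantiomer drawn) | O=C1O[C@H](c2ccc(OCc3ccccc3)cc2)[C@@H](C2(c3ccc(OCc4ccccc4)cc3OCc3ccccc3)SCCCS2)[C@@H]1Cc1ccc(OCc2ccccc2)cc1 | intermediate
14 | 4-bromoresorcinol (4-bromobenzene-1,3-diol) | Oc1ccc(Br)c(O)c1 | starting material
15 | 2,4-bis(benzyloxy)-1-bromobenzene | Brc1ccc(OCc2ccccc2)cc1OCc1ccccc1 | intermediate
16 | 2,4-bis(benzyloxy)phenyllithium (not isolated) | [Li]c1ccc(OCc2ccccc2)cc1OCc1ccccc1 | intermediate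
17 | lithium 2-[2,4-bis(benzyloxy)phenyl]tetrahydrofuran-2-olate derived from 13 (hemiketal carbon undefined; not isolated) | [Li]OC1(c2ccc(OCc3ccccc3)cc2OCc2ccccc2)O[C@H](c2ccc(OCc3ccccc3)cc2)[C@@H](C2(c3ccc(OCc4ccccc4)cc3OCc3ccccc3)SCCCS2)[C@@H]1Cc1ccc(OCc2ccccc2)cc1 | intermediate
18 | 1-[2,4-bis(benzyloxy)phenyl]-2-[4-(benzyloxy)benzyl]-3-{2-[2,4-bis(benzyloxy)phenyl]-1,3-dithian-2-yl}-4-[4-(benzyloxy)phenyl]-4-hydroxybutan-1-one (racemic, one enantiomer drawn; stereocentres as in 13) | O[C@H](c1ccc(OCc2ccccc2)cc1)[C@@H](C1(c2ccc(OCc3ccccc3)cc2OCc2ccccc2)SCCCS1)[C@@H](C(=O)c1ccc(OCc2ccccc2)cc1OCc1ccccc1)Cc1ccc(OCc2ccccc2)cc1 | intermediate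
19 | 1,4-bis[2,4-bis(benzyloxy)phenyl]-2-[4-(benzyloxy)benzyl]-3-{[4-(benzyloxy)phenyl](hydroxy)methyl}butane-1,4-dione (racemic, one enantiomer drawn) | O[C@H](c1ccc(OCc2ccccc2)cc1)[C@@H](C(=O)c1ccc(OCc2ccccc2)cc1OCc1ccccc1)[C@@H](C(=O)c1ccc(OCc2ccccc2)cc1OCc1ccccc1)Cc1ccc(OCc2ccccc2)cc1 | intermediate
20 | meso-(2R,3S)-1,4-bis(2,4-dihydroxyphenyl)-2,3-bis(4-hydroxybenzyl)butane-1,4-dione | O=C(c1ccc(O)cc1O)[C@@H](Cc1ccc(O)cc1)[C@@H](Cc1ccc(O)cc1)C(=O)c1ccc(O)cc1O | target

**Step count**
Total steps: 9. Longest linear sequence: 6 steps (1 → 2 → 5 → 7 → 8 → 9, or 3 → 4 → 5 → 7 → 8 → 9).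

**Steps most likely to fail**

1. Step 5. The dithianyl anion may act as a base and remove the doubly activated C5–H of the butenolide (forming a 2-oxidofuran and returning 9) instead of adding, and the enolate alkylation may be slow or poorly face-selective. The fallback sets out from 4 and comes back at 13. Trans-selective reduction of the γ-hydroxy ynoate (Red-Al, THF, −72 °C) should give ethyl (E)-4-[4-(benzyloxy)phenyl]-4-hydroxybut-2-enoate F1, and silylation (TBSCl, imidazole, DMF) its tert-butyldimethylsilyl ether F2. This open-chain acceptor cannot aromatise on γ-deprotonation, so the same anion 11 followed by bromide 10 should give the open-chain ester ethyl 2-[4-(benzyloxy)benzyl]-3-{2-[2,4-bis(benzyloxy)phenyl]-1,3-dithian-2-yl}-4-[4-(benzyloxy)phenyl]-4-(tert-butyldimethylsilyloxy)butanoate F3 as a diastereomer mixture. TBAF in THF removes the silyl group and the alkoxide lactonises; brief DBU treatment equilibrates C3 to the trans arrangement next to the dithianyl group. Lactone 13 is separated by chromatography from its C5 epimer, the 3,4-trans-4,5-cis lactone F4, and continues at step 7.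

2. Step 7. The hindered lactone carbonyl may be attacked slowly, the aryllithium may instead enolise C3, or the tetrahedral intermediate may collapse early and take up a second aryl group. The fallback sets out from 13 and comes back at 18. Aminolysis with MeONHMe·HCl/Me3Al (CH2Cl2, 0 °C to rt) gives the open-chain N-methoxy-N-methyl 4-hydroxy amide F5. Immediate silylation (TESCl, imidazole, DMF) gives its triethylsilyl ether F6, which can no longer relactonise. Aryllithium 16 (from 15, THF, −78 °C) then adds once through the stable chelated Weinreb intermediate to give the triethylsilyl ether of 18 F7, and HF·pyridine in THF/pyridine at 0 °C returns 18.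

3. Step 8. Once the second carbonyl is exposed, the free benzylic hydroxyl is β to it and γ to the other ketone. Dehydration to an enone, or cyclodehydration of the 1,4-dicarbonyl/hemiketal to a furan, would erase the C2 and/or C3 configuration. The fallback removes the benzylic oxygen before the ketone is unmasked; it sets out from 13 and comes back at 20. Ionic hydrogenolysis of the benzylic lactone C5–O bond (Et3SiH, TFA, CH2Cl2, 0 °C, short exposure to spare the benzyl ethers; the dithiane is acid-stable) should give 2-[4-(benzyloxy)benzyl]-3-{2-[2,4-bis(benzyloxy)phenyl]-1,3-dithian-2-yl}-4-[4-(benzyloxy)phenyl]butanoic acid F8. Coupling with MeONHMe·HCl (EDC·HCl, HOBt, i-Pr2NEt) gives the Weinreb amide F9, and aryllithium 16 at −78 °C the dithiane-masked diketone 1-[2,4-bis(benzyloxy)phenyl]-2-[4-(benzyloxy)benzyl]-3-{2-[2,4-bis(benzyloxy)phenyl]-1,3-dithian-2-yl}-4-[4-(benzyloxy)phenyl]butan-1-one F10. MeI/CaCO3 in aqueous MeCN then gives meso-1,4-bis[2,4-bis(benzyloxy)phenyl]-2,3-bis[4-(benzyloxy)benzyl]butane-1,4-dione F11, which carries no hydroxyl, and hydrogenolysis (H2, Pd/C, THF–MeOH) gives 20.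

**Further compounds**
F1 | step 5 | ethyl (E)-4-[4-(benzyloxy)phenyl]-4-hydroxybut-2-enoate (racemic, one enantiomer drawn) | CCOC(=O)/C=C/[C@H](O)c1ccc(OCc2ccccc2)cc1
F2 | step 5 | ethyl (E)-4-[4-(benzyloxy)phenyl]-4-(tert-butyldimethylsilyloxy)but-2-enoate (racemic, one enantiomer drawn) | CCOC(=O)/C=C/[C@H](O[Si](C)(C)C(C)(C)C)c1ccc(OCc2ccccc2)cc1
F3 | step 5 | ethyl 2-[4-(benzyloxy)benzyl]-3-{2-[2,4-bis(benzyloxy)phenyl]-1,3-dithian-2-yl}-4-[4-(benzyloxy)phenyl]-4-(tert-butyldimethylsilyloxy)butanoate (diastereomer mixture) | CCOC(=O)C(Cc1ccc(OCc2ccccc2)cc1)C(C(O[Si](C)(C)C(C)(C)C)c1ccc(OCc2ccccc2)cc1)C1(c2ccc(OCc3ccccc3)cc2OCc2ccccc2)SCCCS1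
F4 | step 5 | 3,4-trans-4,5-cis epimer of 13 (C5 epimer; racemic, one enantiomer drawn) | O=C1O[C@@H](c2ccc(OCc3ccccc3)cc2)[C@@H](C2(c3ccc(OCc4ccccc4)cc3OCc3ccccc3)SCCCS2)[C@@H]1Cc1ccc(OCc2ccccc2)cc1
F5 | step 7 | 2-[4-(benzyloxy)benzyl]-3-{2-[2,4-bis(benzyloxy)phenyl]-1,3-dithian-2-yl}-4-[4-(benzyloxy)phenyl]-4-hydroxy-N-methoxy-N-methylbutanamide (racemic, one enantiomer drawn) | O[C@H](c1ccc(OCc2ccccc2)cc1)[C@@H](C1(c2ccc(OCc3ccccc3)cc2OCc2ccccc2)SCCCS1)[C@@H](C(=O)N(C)OC)Cc1ccc(OCc2ccccc2)cc1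
F6 | step 7 | triethylsilyl ether of F5 (racemic, one enantiomer drawn) | CC[Si](CC)(CC)O[C@H](c1ccc(OCc2ccccc2)cc1)[C@@H](C1(c2ccc(OCc3ccccc3)cc2OCc2ccccc2)SCCCS1)[C@@H](C(=O)N(C)OC)Cc1ccc(OCc2ccccc2)cc1
F7 | step 7 | triethylsilyl ether of 18 (racemic, one enantiomer drawn) | CC[Si](CC)(CC)O[C@H](c1ccc(OCc2ccccc2)cc1)[C@@H](C1(c2ccc(OCc3ccccc3)cc2OCc2ccccc2)SCCCS1)[C@@H](C(=O)c1ccc(OCc2ccccc2)cc1OCc1ccccc1)Cc1ccc(OCc2ccccc2)cc1
F8 | step 8 | 2-[4-(benzyloxy)benzyl]-3-{2-[2,4-bis(benzyloxy)phenyl]-1,3-dithian-2-yl}-4-[4-(benzyloxy)phenyl]butanoic acid (racemic, one enantiomer drawn) | C(c1ccc(OCc2ccccc2)cc1)[C@@H](C1(c2ccc(OCc3ccccc3)cc2OCc2ccccc2)SCCCS1)[C@@H](C(=O)O)Cc1ccc(OCc2ccccc2)cc1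
F9 | step 8 | N-methoxy-N-methyl amide of F8 (racemic, one enantiomer drawn) | C(c1ccc(OCc2ccccc2)cc1)[C@@H](C1(c2ccc(OCc3ccccc3)cc2OCc2ccccc2)SCCCS1)[C@@H](C(=O)N(C)OC)Cc1ccc(OCc2ccccc2)cc1
F10 | step 8 | 1-[2,4-bis(benzyloxy)phenyl]-2-[4-(benzyloxy)benzyl]-3-{2-[2,4-bis(benzyloxy)phenyl]-1,3-dithian-2-yl}-4-[4-(benzyloxy)phenyl]butan-1-one (racemic, one enantiomer drawn) | C(c1ccc(OCc2ccccc2)cc1)[C@@H](C1(c2ccc(OCc3ccccc3)cc2OCc2ccccc2)SCCCS1)[C@@H](C(=O)c1ccc(OCc2ccccc2)cc1OCc1ccccc1)Cc1ccc(OCc2ccccc2)cc1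
F11 | step 8 | meso-1,4-bis[2,4-bis(benzyloxy)phenyl]-2,3-bis[4-(benzyloxy)benzyl]butane-1,4-dione | C(c1ccc(OCc2ccccc2)cc1)[C@@H](C(=O)c1ccc(OCc2ccccc2)cc1OCc1ccccc1)[C@@H](C(=O)c1ccc(OCc2ccccc2)cc1OCc1ccccc1)Cc1ccc(OCc2ccccc2)cc1
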